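**Numbering used throughout.** Ring: O1, C2 (methyl, side chain), C3 (oxygen), C4, C5, C6 (exocyclic alkene to C1'), C7. Exocyclic unit: C1'H=, C2'H2–O. Side chain: C1''–C8'' (methyl on C4'', hydroxyl on C5'', C7''=C8'' alkene). Compounds 1–33 are defined in the steps and in the compound list.

## Analysis of the target

Compound 33 is a monocyclic oxepane. C2 is a fully substituted ether carbon carrying a methyl group and the chain C1''–C8''; C3 bears an acetate; C6 carries an exocyclic alkene C6=C1' whose outer carbon is bonded to the acetoxymethylene C2'.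

There are four stereocentres in two isolated pairs. C2 (S) and C3 (R) are neighbours on the ring, with the C3 oxygen on the same face as the C2 methyl group and opposite to C1''. C4'' (R) and C5'' (R) are neighbours in the chain with methyl and hydroxyl syn. Three methylene groups (C1''–C3'') separate the pairs, so neither can control the other.

The C6=C1' alkene is E: C2' lies on the side of C5 and away from C7.

Sensitive points are the allylic acetate (ionisable, base-labile) and the two trisubstituted alkenes (acid, electrophilic oxidants, metal carbenes). The end game must also leave two hydroxyls acetylated (C3, C2') and one free (C5'').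

The difficulty is concentrated in the seven-membered ring with a tetrasubstituted C2 next to oxygenated C3, and in the geometry of the exocyclic alkene.

The strategy rests on the C2–C3 bond. Two adjacent oxygen-bearing carbons, one of them bonded to O1 and methyl-substituted, are what forms when a carbonyl-derived radical at C3 adds to the oxygen-bearing carbon of an O1-bound, methyl-substituted vinyl acceptor. C1'' then emerges carrying the activating group of the acceptor, which serves to attach the chain.

## Retrosynthetic reasoning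

**33 ⇒ 32 ⇒ 31 ⇒ 30 (oxygen differentiation).** Of three hydroxyls, two must be acetylated and the C5'' one must stay free. The C5'' oxygen is therefore carried as a p-methoxybenzyl ether and released oxidatively as the last operation (33 from 32). The two ring-side oxygens are carried as silyl ethers, so that one fluoride treatment of 30 exposes exactly the pair to be acetylated (31, then 32). No C–C bond is cut here; the gain is that no selective acylation is ever needed.

**30 ⇒ 29 ⇒ 17 + 27 (C1''–C2'' bond).** After the ring-forming step C1'' carries sulfur, which makes it the natural carbanion site. The bond cut is an unbranched CH2–CH2 link, three atoms from C4'' and one from C2, so the two stereo-pairs are made in separate fragments and no stereocentre is formed in the coupling. Forward, the lithiated sulfone 28 must be alkylated by the primary iodide 27, and the sulfonyl group of 29 must then be removed reductively without opening the ring.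

**17 ⇒ 16 ⇒ 15 (sulfur and C3 oxygen adjustment).** The sulfone is the better carbanion-stabilising group and is inert to silyl triflates, whereas the sulfoxide would be activated by them. Hence oxidation (16) comes before silylation (17). Oxidation also removes the sulfur stereocentre once it has done its work.

**15 ⇒ 14 (C2–C3 bond, ring closure).** This is the disconnection that defines the route. Cutting C2–C3 removes the ring and both ring stereocentres at once and leaves aldehyde 14, whose only stereocentre is sulfur because C6 is sp2. Forward, a ketyl at C3 must add to C2 of the vinyl sulfoxide in a seven-membered closure, place the hydroxyl trans to C1'', and choose one face of C2 under the influence of sulfur. Other cuts of the ring (C–O bonds, C5–C6) would not create the C2/C3 pair in the same step.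

**14 ⇒ 13 ⇒ 9 + 12; 12 ⇒ 10 + 11 (O1–C2 bond, sulfur stereocentre).** The enol ether is opened at O1–C2 to the C7 alcohol 9 and the alkynyl sulfoxide 12; forward this is an oxa-Michael addition that must give the E enol ether. The aldehyde stays masked as the diethyl acetal (13) until after this step, because a free C7 hydroxyl and a C3 aldehyde would close to a six-membered lactol. Sulfoxide 12 comes from sulfinate ester 10 and Grignard reagent 11. This displacement inverts sulfur, so the sulfur geometry wanted in 14 requires the (R)-sulfinate of the (1S,2R,5S)-configured terpene alcohol. Its more common mirror-image ester would lead to the enantiomer of 12.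

**9 ⇒ 8 ⇒ 5 + 6 (C5–C6 bond).** Cutting C5–C6 separates a three-carbon aldehyde equivalent (6, used as borane 7) from a four-carbon vinyl iodide 5. The coupling is stereoretentive, so the alkene geometry is decided earlier and only carried through. Oxidative removal of the p-methoxybenzyl group of 8 then frees the C7 hydroxyl (9).

**5 ⇒ 4 ⇒ 2 ⇒ 1 (alkene geometry).** Vinyl iodide 4 is traced to the propargylic alcohol 2 by a hydroxyl-directed trans-hydroalumination and iodination, which puts iodine on C6 cis to C2'; this is the step that fixes the E geometry of 33. Ether 2 is the mono-protected form of the symmetrical diol 1, so the two ends of a four-carbon building block are told apart at the outset.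

**27 ⇒ 26 ⇒ 24 ⇒ 23 ⇒ 19 + 20; 19 ⇒ 18 (side chain).** The C4''–C5'' bond is cut in the crotylation sense: aldehyde 19 and the (Z)-crotyl unit of 20 (as borane 22) give the syn methyl/hydroxyl pair in one step with reagent control of the absolute configuration. The vinyl group of 23 is the latent C2''–C3'' unit; after protection (24), hydroboration–oxidation (26) and iodination give 27. Aldehyde 19 is the oxidation product of alcohol 18.

## Alternatives that were turned down

**Alternative 1: ring expansion of a cyclohexanone.**
- Disconnection: the two bonds of the ring oxygen (O1–C2, O1–C7) are traced back to one C–C bond of a six-membered ketone.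
- Key step: lactone A1 would arise from cyclohexanone A2 by Baeyer–Villiger oxidation (bis(trimethylsilyl) peroxide, SnCl4, trans-cyclohexane-1,2-diamine), the fully substituted carbon migrating with retention. A2 would come from enantioselective mono-reduction of the prochiral dione A3 and silylation.
- For: ring expansion avoids an entropically costly seven-membered closure. The migratory preference of the quaternary carbon makes the regiochemistry safe, and the peroxide system spares the allyl group. Both ring stereocentres rest on a well-understood desymmetrisation. On certainty of absolute configuration and of ring formation this plan is stronger than the chosen one.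
- Against: the key step creates no stereocentre, and A1 is far from 33. C7 arrives as a lactone carbonyl. It must be reduced to CH2 after the C6 alkylidene has been installed by aldol–dehydration, which means reducing a lactol next to an allylic system where ionisation invites transposition. The whole C4''–C8'' portion must still be grown from the allyl group by a second fragment coupling.
- Comparison: the sequence after the key step is expected to be clearly longer than the twelve steps that follow the samarium cyclisation. In exchange for its less certain induction, the chosen route delivers C7 at the ether oxidation level, the alkylidene in place with defined geometry, and a sulfur handle at C1''.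

**Alternative 2: enyne metathesis, then 1,4-hydroboration.**
- Disconnection: C5–C6 together with the exocyclic alkene.
- Key step: diene A4 from enyne A5 by ring-closing enyne metathesis (second-generation Grubbs catalyst, ethylene). The allyl group on C3 and the propargyl ether on O1 are joined so that C5=C6 becomes endocyclic and C6 carries a vinyl group. A cis-selective 1,4-hydroboration–oxidation (for example Ni(cod)2/PCy3 with pinacolborane) would then add hydrogen to C5 and oxygen to C2', leaving C6=C1' with C2' cis to C5.
- For: the complete side chain is present before ring closure, so the end game is very short. Enyne metathesis to seven-membered dienes is dependable, and the 1,4-addition is an economical way to set the alkene geometry. In convergence and in steps after the key step it is stronger than the chosen plan.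
- Against: no stereocentre is formed in the key step, so the C2/C3 pair must be built on an open chain. The tertiary C2 hydroxyl must then be propargylated next to an acetate (hindered alkoxide, acyl migration). The trisubstituted C7''=C8'' alkene is a competent partner for the ruthenium carbene under ethylene, so truncation of the chain terminus competes with ring closure. The nickel step must respect an allylic C7–O1 bond that can ionise.
- Comparison: the chosen route keeps metal-carbene chemistry away from the side-chain alkene and forms C2 and C3 in the ring-closing event from a precursor without any carbon stereocentre.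

**Alternative 3: cyclopropanol ring opening and coupling.**
- Disconnection: C5–C6, with C5 as a homoenolate.
- Key step: oxepanone A6 from the vinyl iodide–cyclopropanol A7. Zerovalent palladium (Pd2(dba)3 with a bulky phosphine) inserts into the C6–I bond, the palladium alkoxide of the cyclopropanol undergoes β-carbon elimination to place palladium on C5, and reductive elimination closes the ring.
- For: ring and C5–C6 bond form in one step from a fully elaborated chain, and no auxiliary is needed. The alkene geometry is fixed in the vinyl iodide by the same hydroalumination–iodination logic as in the chosen route, so the two are equal on that point.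
- Against: reductive elimination must occur from an eight-membered palladacycle while the C5-bound palladium has β-hydrogens on C4, so β-hydride elimination to an enone is the expected competitor. The C3 ketone of A6 must then be reduced with the hydride choosing between faces that differ only in methyl versus a CH2 chain on the neighbouring quaternary carbon, so C3 needs reagent control of uncertain strength. C2 must be made earlier as a tertiary ether by alkylating a hindered tertiary alkoxide.
- Comparison: stronger in convergence; weaker in stereocontrol at C3 and in certainty of the closure. The chosen route forms C3 with the ring and in the correct relative sense.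

Key step: step 9

Assumption: the ketyl is taken to attack the alkene face that carries the S–O bond in the rotamer whose sulfur lone pair eclipses the C2 methyl group; on this model the (S)-sulfoxide 14 gives the ring configuration of 33. In 15–17 and 29 the C2 descriptor reads R only because sulfur on C1'' changes the priorities.

## Route

Step 1
Reactants: 1 but-2-yne-1,4-diol
Product: 2 4-[(4-methoxybenzyl)oxy]but-2-yn-1-ol
Conditions: 1 (3 equiv), NaH (1 equiv), THF–DMF, 0 °C; 4-methoxybenzyl chloride (1 equiv), Bu4NI (cat.), 0 °C to rt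
Reagents that add atoms: 4-methoxybenzyl chloride, COc1ccc(CCl)cc1
Why: Williamson etherification; the excess of the cheap symmetrical diol suppresses bis-alkylation and is washed out with water. The ether oxygen introduced here is the future C7 oxygen, kept distinct from the free C2' hydroxyl.

Step 2
Reactants: 2 4-[(4-methoxybenzyl)oxy]but-2-yn-1-ol
Product: 4 (Z)-3-iodo-4-[(4-methoxybenzyl)oxy]but-2-en-1-ol, via cyclic sodium alkenylalanate 3 (not isolated)
Conditions: NaAlH2(OCH2CH2OMe)2, THF, 0 °C; EtOAc; then I2, THF, −78 °C to 0 °C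
Reagents that add atoms: iodine, [I][I]
Why: Hydroxyl-directed trans-hydroalumination: the alkoxy-bound aluminium hydride delivers hydride to C1' and aluminium to C6 inside a five-membered ring, and iodinolysis of the C–Al bond with retention leaves iodine cis to C2'. The sequence is run cold so that alanate 3 does not expel the C7 ether oxygen to form an allene.

Step 3
Reactants: 4 (Z)-3-iodo-4-[(4-methoxybenzyl)oxy]but-2-en-1-ol
Product: 5 (Z)-tert-butyl({3-iodo-4-[(4-methoxybenzyl)oxy]but-2-en-1-yl}oxy)diphenylsilane
Conditions: t-BuPh2SiCl, imidazole, CH2Cl2, 0 °C to rt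
Reagents that add atoms: tert-butyl(chloro)diphenylsilane, CC(C)(C)[Si](Cl)(c1ccccc1)c1ccccc1
Why: Standard silylation of a primary allylic alcohol; the tert-butyldiphenylsilyl ether is chosen because it should survive the oxidative, acidic, reductive and carbanion conditions up to step 19.

Step 4
Reactants: 5 (Z)-tert-butyl({3-iodo-4-[(4-methoxybenzyl)oxy]but-2-en-1-yl}oxy)diphenylsilane; 6 acrolein diethyl acetal (3,3-diethoxyprop-1-ene)
Product: 8 (E)-tert-butyl[(6,6-diethoxy-3-{[(4-methoxybenzyl)oxy]methyl}hex-2-en-1-yl)oxy]diphenylsilane, via 9-(3,3-diethoxypropyl)-9-borabicyclo[3.3.1]nonane 7 (not isolated)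
Conditions: 6, 9-BBN-H, THF, 0 °C to rt; then 5, PdCl2(dppf) (5 mol%), AsPh3, Cs2CO3, DMF–H2O, rt
Reagents that add atoms: none
Why: B-alkyl Suzuki–Miyaura coupling: anti-Markovnikov hydroboration of 6 gives the primary borane 7, and oxidative addition of zerovalent palladium into the C6–I bond, transmetallation and reductive elimination all proceed with retention, so C5 takes the place of iodine cis to C2'. The acetal carries C3 at the aldehyde oxidation level through the next steps.

Step 5
Reactants: 8 (E)-tert-butyl[(6,6-diethoxy-3-{[(4-methoxybenzyl)oxy]methyl}hex-2-en-1-yl)oxy]diphenylsilane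
Product: 9 (E)-2-{2-[(tert-butyldiphenylsilyl)oxy]ethylidene}-5,5-diethoxypentan-1-ol
Conditions: DDQ, CH2Cl2–pH 7 phosphate buffer (10:1), 0 °C
Reagents that add atoms: none
Why: Oxidative cleavage of the p-methoxybenzyl ether by hydride abstraction and hydrolysis of the oxocarbenium ion; the buffer keeps the medium neutral so that the diethyl acetal neither hydrolyses nor exchanges with the liberated C7 hydroxyl, and a short contact time at 0 °C avoids oxidation of the allylic alcohol.

Step 6
Reactants: 10 (1S,2R,5S)-menthyl (R)-p-toluenesulfinate; 11 prop-1-ynylmagnesium bromide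
Product: 12 (R)-1-methyl-4-(prop-1-yn-1-ylsulfinyl)benzene
Conditions: toluene–THF, −20 °C to 0 °C
Reagents that add atoms: none
Why: Andersen sulfoxide synthesis: the alkynyl Grignard reagent displaces menthoxide at sulfur with inversion, so the (R)-sulfinate gives the alkynyl sulfoxide with the sulfur geometry needed in 14 (descriptor R here because propynyl outranks p-tolyl).

Step 7
Reactants: 9 (E)-2-{2-[(tert-butyldiphenylsilyl)oxy]ethylidene}-5,5-diethoxypentan-1-ol; 12 (R)-1-methyl-4-(prop-1-yn-1-ylsulfinyl)benzene
Product: 13 tert-butyl{[(E)-6,6-diethoxy-3-({[(E)-1-((S)-p-tolylsulfinyl)prop-1-en-2-yl]oxy}methyl)hex-2-en-1-yl]oxy}diphenylsilane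
Conditions: NaH (0.2 equiv), THF, 0 °C to rt
Reagents that add atoms: none
Why: Base-catalysed oxa-Michael addition of the C7 alkoxide to the β-carbon of the alkynyl sulfoxide forms O1–C2; reversible addition–elimination of alkoxide should equilibrate the enol ether to the E isomer with the alkoxy group trans to sulfur, and sulfur is not touched. Silyl migration from C2' is excluded because C2' and C7 are trans across the C6=C1' bond.

Step 8
Reactants: 13 tert-butyl{[(E)-6,6-diethoxy-3-({[(E)-1-((S)-p-tolylsulfinyl)prop-1-en-2-yl]oxy}methyl)hex-2-en-1-yl]oxy}diphenylsilane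
Product: 14 (E)-6-[(tert-butyldiphenylsilyl)oxy]-4-({[(E)-1-((S)-p-tolylsulfinyl)prop-1-en-2-yl]oxy}methyl)hex-4-enal
Conditions: PPTS (cat.), acetone–H2O (10:1), rt
Reagents that add atoms: water, O
Why: Mild acid hydrolysis of the diethyl acetal; the enol ether is deactivated towards protonation at C1'' by the sulfinyl group and the tert-butyldiphenylsilyl ether is acid-stable, so only the acetal should react. The aldehyde is unmasked only now because a free C7 hydroxyl would have closed onto it as a six-membered lactol.

Step 9
Reactants: 14 (E)-6-[(tert-butyldiphenylsilyl)oxy]-4-({[(E)-1-((S)-p-tolylsulfinyl)prop-1-en-2-yl]oxy}methyl)hex-4-enal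
Product: 15 (2R,3R)-6-{(E)-2-[(tert-butyldiphenylsilyl)oxy]ethylidene}-2-methyl-2-{[(S)-p-tolylsulfinyl]methyl}oxepan-3-ol
Conditions: SmI2 (3 equiv), MeOH (5 equiv), THF (0.01 M), 0 °C
Reagents that add atoms: none
Why: SmI2 transfers one electron to the C3 aldehyde; the trivalent-samarium ketyl adds to C2 of the electron-poor vinyl sulfoxide, a second electron turns the C1'' radical into the α-sulfinyl organosamarium, and methanol protonates it before it can expel O1. The closest known reaction type is the SmI2-mediated reductive cyclisation of aldehydes onto β-alkoxyacrylates and β-alkoxyvinyl sulfoxides, which gives 2,3-trans 3-hydroxy cyclic ethers, oxepanes included, and tolerates a β-methyl group on the acceptor. The oxepane closes in the 7-exo-trig mode (C3 to C2, C1'' left outside the ring); addition of the ketyl to the C6=C1' alkene would be 4-exo or 5-endo onto an unactivated alkene and should not compete. C3 is controlled by the samarium bridge between the ketyl oxygen and the sulfinyl oxygen: in the folded transition state the C3–O and C2–C1'' bonds are both pseudo-equatorial and gauche, which places the hydroxyl trans to C1'' and cis to the methyl group. C2 is controlled by sulfur: allylic strain with the cis methyl group puts the sulfur lone pair in the alkene plane, S–O on one face and p-tolyl on the other, and the chelated ketyl is delivered to the S–O face, which for the (S)-sulfoxide is the face leading to the C2 configuration of 33. The step needs chemoselectivity for the aldehyde over the sulfoxide and the allylic ethers (the aldehyde is reduced far more easily at 0 °C without HMPA), cyclisation over pinacol coupling or simple reduction (high dilution, polarised acceptor), and facial selectivity, which only the sulfinyl group can provide because C6 is sp2 and there is no other stereocentre. If the two faces react at similar rates the products are diastereomers and separable, and step 10 then removes the sulfur stereocentre.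

Step 10
Reactants: 15 (2R,3R)-6-{(E)-2-[(tert-butyldiphenylsilyl)oxy]ethylidene}-2-methyl-2-{[(S)-p-tolylsulfinyl]methyl}oxepan-3-ol
Product: 16 (2R,3R)-6-{(E)-2-[(tert-butyldiphenylsilyl)oxy]ethylidene}-2-methyl-2-(p-tolylsulfonylmethyl)oxepan-3-ol
Conditions: (NH4)6Mo7O24·4H2O (10 mol%), 30% H2O2, EtOH, 0 °C to rt
Reagents that add atoms: hydrogen peroxide, OO
Why: Peroxomolybdate-catalysed oxidation of the sulfoxide to the sulfone; sulfur should be oxidised far faster than a trisubstituted alkene flanked by two allylic oxygens, whereas a peracid would risk epoxidation. The sulfur stereocentre, no longer needed, disappears.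

Step 11
Reactants: 16 (2R,3R)-6-{(E)-2-[(tert-butyldiphenylsilyl)oxy]ethylidene}-2-methyl-2-(p-tolylsulfonylmethyl)oxepan-3-ol
Product: 17 tert-butyl{[(2R,3R)-6-{(E)-2-[(tert-butyldiphenylsilyl)oxy]ethylidene}-2-methyl-2-(p-tolylsulfonylmethyl)oxepan-3-yl]oxy}dimethylsilane
Conditions: t-BuMe2SiOTf, 2,6-lutidine, CH2Cl2, −78 °C to 0 °C
Reagents that add atoms: tert-butyldimethylsilyl trifluoromethanesulfonate, CC(C)(C)[Si](C)(C)OS(=O)(=O)C(F)(F)F
Why: Silyl triflate silylation of the hindered secondary alcohol next to the quaternary C2; it is placed after step 10 because a silyl triflate would activate the sulfoxide towards Pummerer-type chemistry, whereas the sulfone is inert.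

Step 12
Reactants: 18 4-methylpent-3-en-1-ol
Product: 19 4-methylpent-3-enal
Conditions: Dess–Martin periodinane, NaHCO3, CH2Cl2, 0 °C; solution used directly
Reagents that add atoms: none
Why: Dess–Martin oxidation under buffered, non-basic conditions should give the β,γ-unsaturated aldehyde without migration of the alkene into conjugation; the volatile aldehyde is used at once.

Step 13
Reactants: 19 4-methylpent-3-enal; 20 (Z)-but-2-ene
Product: 23 (3R,4R)-3,7-dimethylocta-1,6-dien-4-ol, via (Z)-but-2-enylpotassium 21 (not isolated), via (Z)-but-2-enyldiisopinocampheylborane 22 (not isolated)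
Conditions: 20, KOt-Bu, n-BuLi, THF, −78 to −45 °C; (−)-Ipc2BOMe, −78 °C; BF3·OEt2; 19, −78 °C; then NaOH, H2O2, rt
Reagents that add atoms: none
Why: Brown crotylboration: the (Z)-crotylborane reacts through a closed chair transition state, so the Z geometry gives the syn methyl/hydroxyl pair (C4'', C5''), and the isopinocampheyl groups derived from (+)-α-pinene direct attack to the Si face of the aldehyde, giving the (3R,4R) alcohol. Low temperature keeps 21 and 22 configurationally intact.

Step 14
Reactants: 23 (3R,4R)-3,7-dimethylocta-1,6-dien-4-ol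
Product: 24 1-({[(3R,4R)-3,7-dimethylocta-1,6-dien-4-yl]oxy}methyl)-4-methoxybenzene
Conditions: NaH, 4-methoxybenzyl chloride, Bu4NI (cat.), DMF, 0 °C to rt
Reagents that add atoms: 4-methoxybenzyl chloride, COc1ccc(CCl)cc1
Why: Williamson etherification of the secondary alkoxide; the p-methoxybenzyl ether is the one protecting group that can be removed at the end without touching acetates.

Step 15
Reactants: 24 1-({[(3R,4R)-3,7-dimethylocta-1,6-dien-4-yl]oxy}methyl)-4-methoxybenzene
Product: 26 (3R,4R)-4-[(4-methoxybenzyl)oxy]-3,7-dimethyloct-6-en-1-ol, via 9-{(3R,4R)-4-[(4-methoxybenzyl)oxy]-3,7-dimethyloct-6-en-1-yl}-9-borabicyclo[3.3.1]nonane 25 (not isolated)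
Conditions: 9-BBN-H, THF, 0 °C to rt; then NaOH, H2O2, 0 °C
Reagents that add atoms: hydrogen peroxide, OO
Why: Hydroboration–oxidation with a bulky dialkylborane, which adds to the monosubstituted alkene (boron on the terminal carbon, the future C2'') much faster than to the trisubstituted C7''=C8'' alkene.

Step 16
Reactants: 26 (3R,4R)-4-[(4-methoxybenzyl)oxy]-3,7-dimethyloct-6-en-1-ol
Product: 27 1-({[(3R,4R)-1-iodo-3,7-dimethyloct-6-en-4-yl]oxy}methyl)-4-methoxybenzene
Conditions: I2, PPh3, imidazole, CH2Cl2, 0 °C
Reagents that add atoms: iodine, [I][I]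
Why: Appel-type iodination (iodophosphonium activation, SN2 displacement at the primary carbon) under neutral conditions that leave the p-methoxybenzyl ether and the alkene alone.

Step 17
Reactants: 17 tert-butyl{[(2R,3R)-6-{(E)-2-[(tert-butyldiphenylsilyl)oxy]ethylidene}-2-methyl-2-(p-tolylsulfonylmethyl)oxepan-3-yl]oxy}dimethylsilane; 27 1-({[(3R,4R)-1-iodo-3,7-dimethyloct-6-en-4-yl]oxy}methyl)-4-methoxybenzene
Product: 29 tert-butyl{[(2R,3R)-6-{(E)-2-[(tert-butyldiphenylsilyl)oxy]ethylidene}-2-{(4R,5R)-5-[(4-methoxybenzyl)oxy]-4,8-dimethyl-1-(p-tolylsulfonyl)non-7-en-1-yl}-2-methyloxepan-3-yl]oxy}dimethylsilane (both C1'' epimers), via C1''-lithiated sulfone 28 (not isolated)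
Conditions: n-BuLi, THF–HMPA, −78 °C; then 27, −78 to −40 °C
Reagents that add atoms: none
Why: Alkylation of an α-sulfonyl carbanion with an unhindered primary iodide forms C1''–C2''; HMPA raises the reactivity of the neopentylic carbanion, and the temperature is kept low so that 28 does not open the ring by β-elimination of O1. The new stereocentre at C1'' forms as a mixture and is removed in step 18.

Step 18
Reactants: 29 tert-butyl{[(2R,3R)-6-{(E)-2-[(tert-butyldiphenylsilyl)oxy]ethylidene}-2-{(4R,5R)-5-[(4-methoxybenzyl)oxy]-4,8-dimethyl-1-(p-tolylsulfonyl)non-7-en-1-yl}-2-methyloxepan-3-yl]oxy}dimethylsilane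
Product: 30 tert-butyl{[(2S,3R)-6-{(E)-2-[(tert-butyldiphenylsilyl)oxy]ethylidene}-2-{(4R,5R)-5-[(4-methoxybenzyl)oxy]-4,8-dimethylnon-7-en-1-yl}-2-methyloxepan-3-yl]oxy}dimethylsilane
Conditions: 6% Na/Hg, Na2HPO4, MeOH–THF, −20 °C
Reagents that add atoms: none
Why: Reductive desulfonylation by electron transfer: the radical anion loses sulfinate and the C1'' radical or anion should be protonated by methanol faster than it can expel the poor ether leaving group O1. With sulfur gone the C2 descriptor becomes S although nothing changes in space.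

Step 19
Reactants: 30 tert-butyl{[(2S,3R)-6-{(E)-2-[(tert-butyldiphenylsilyl)oxy]ethylidene}-2-{(4R,5R)-5-[(4-methoxybenzyl)oxy]-4,8-dimethylnon-7-en-1-yl}-2-methyloxepan-3-yl]oxy}dimethylsilane
Product: 31 (2S,3R)-6-[(E)-2-hydroxyethylidene]-2-{(4R,5R)-5-[(4-methoxybenzyl)oxy]-4,8-dimethylnon-7-en-1-yl}-2-methyloxepan-3-ol
Conditions: Bu4NF, THF, rt to 50 °C
Reagents that add atoms: none
Why: Fluoride cleaves both silyl ethers (warming is needed for the hindered C3 ether) and leaves the p-methoxybenzyl ether, exposing exactly the two hydroxyls that are acetylated in 33.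

Step 20
Reactants: 31 (2S,3R)-6-[(E)-2-hydroxyethylidene]-2-{(4R,5R)-5-[(4-methoxybenzyl)oxy]-4,8-dimethylnon-7-en-1-yl}-2-methyloxepan-3-ol
Product: 32 (2S,3R)-3-acetoxy-6-[(E)-2-acetoxyethylidene]-2-{(4R,5R)-5-[(4-methoxybenzyl)oxy]-4,8-dimethylnon-7-en-1-yl}-2-methyloxepane
Conditions: Ac2O, pyridine, DMAP (cat.), CH2Cl2, rt
Reagents that add atoms: acetic anhydride, CC(=O)OC(C)=O
Why: DMAP-catalysed acylation acetylates the primary allylic and the hindered secondary hydroxyl; C5'' is still masked.

Step 21
Reactants: 32 (2S,3R)-3-acetoxy-6-[(E)-2-acetoxyethylidene]-2-{(4R,5R)-5-[(4-methoxybenzyl)oxy]-4,8-dimethylnon-7-en-1-yl}-2-methyloxepane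
Product: 33 (2S,3R)-3-acetoxy-6-[(E)-2-acetoxyethylidene]-2-[(4R,5R)-5-hydroxy-4,8-dimethylnon-7-en-1-yl]-2-methyloxepane (CNP0194639.1)
Conditions: DDQ, CH2Cl2–pH 7 phosphate buffer (10:1), 0 °C
Reagents that add atoms: none
Why: Oxidative removal of the p-methoxybenzyl ether under buffered conditions frees the C5'' hydroxyl; the acetates, including the allylic one, and the trisubstituted alkenes should be inert to DDQ at 0 °C.

## Compound list

1 | but-2-yne-1,4-diol | OCC#CCO | starting material
2 | 4-[(4-methoxybenzyl)oxy]but-2-yn-1-ol | OCC#CCOCc1ccc(OC)cc1 | intermediate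
3 | sodium 2,2-bis(2-methoxyethoxy)-3-{[(4-methoxybenzyl)oxy]methyl}-1-oxa-2-aluminacyclopent-3-en-2-uide (cyclic alkenylalanate) | [Na+].COCCO[Al-]1(OCCOC)OCC=C1COCc1ccc(OC)cc1 | intermediate
4 | (Z)-3-iodo-4-[(4-methoxybenzyl)oxy]but-2-en-1-ol | OC/C=C(\I)COCc1ccc(OC)cc1 | intermediate
5 | (Z)-tert-butyl({3-iodo-4-[(4-methoxybenzyl)oxy]but-2-en-1-yl}oxy)diphenylsilane | CC(C)(C)[Si](c1ccccc1)(c1ccccc1)OC/C=C(\I)COCc1ccc(OC)cc1 | intermediate
6 | acrolein diethyl acetal (3,3-diethoxyprop-1-ene) | C=CC(OCC)OCC | starting material
7 | 9-(3,3-diethoxypropyl)-9-borabicyclo[3.3.1]nonane | CCOC(CCB1C2CCCC1CCC2)OCC | intermediate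
8 | (E)-tert-butyl[(6,6-diethoxy-3-{[(4-methoxybenzyl)oxy]methyl}hex-2-en-1-yl)oxy]diphenylsilane | CC(C)(C)[Si](c1ccccc1)(c1ccccc1)OC/C=C(\CCC(OCC)OCC)COCc1ccc(OC)cc1 | intermediate
9 | (E)-2-{2-[(tert-butyldiphenylsilyl)oxy]ethylidene}-5,5-diethoxypentan-1-ol | CC(C)(C)[Si](c1ccccc1)(c1ccccc1)OC/C=C(\CCC(OCC)OCC)CO | intermediate
10 | (1S,2R,5S)-menthyl (R)-p-toluenesulfinate | C[C@H]1CC[C@@H]([C@H](C1)O[S@@](=O)c1ccc(C)cc1)C(C)C | starting material
11 | prop-1-ynylmagnesium bromide | CC#C[Mg]Br | starting material
12 | (R)-1-methyl-4-(prop-1-yn-1-ylsulfinyl)benzene | CC#C[S@](=O)c1ccc(C)cc1 | intermediate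
13 | tert-butyl{[(E)-6,6-diethoxy-3-({[(E)-1-((S)-p-tolylsulfinyl)prop-1-en-2-yl]oxy}methyl)hex-2-en-1-yl]oxy}diphenylsilane | CCOC(CC/C(=C\CO[Si](c1ccccc1)(c1ccccc1)C(C)(C)C)CO/C(C)=C/[S@](=O)c1ccc(C)cc1)OCC | intermediate
14 | (E)-6-[(tert-butyldiphenylsilyl)oxy]-4-({[(E)-1-((S)-p-tolylsulfinyl)prop-1-en-2-yl]oxy}methyl)hex-4-enal | O=CCC/C(=C\CO[Si](c1ccccc1)(c1ccccc1)C(C)(C)C)CO/C(C)=C/[S@](=O)c1ccc(C)cc1 | intermediate
15 | (2R,3R)-6-{(E)-2-[(tert-butyldiphenylsilyl)oxy]ethylidene}-2-methyl-2-{[(S)-p-tolylsulfinyl]methyl}oxepan-3-ol | CC(C)(C)[Si](c1ccccc1)(c1ccccc1)OC/C=C1\CC[C@@H](O)[C@](C)(C[S@](=O)c2ccc(C)cc2)OC1 | intermediate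
16 | (2R,3R)-6-{(E)-2-[(tert-butyldiphenylsilyl)oxy]ethylidene}-2-methyl-2-(p-tolylsulfonylmethyl)oxepan-3-ol | CC(C)(C)[Si](c1ccccc1)(c1ccccc1)OC/C=C1\CC[C@@H](O)[C@](C)(CS(=O)(=O)c2ccc(C)cc2)OC1 | intermediate
17 | tert-butyl{[(2R,3R)-6-{(E)-2-[(tert-butyldiphenylsilyl)oxy]ethylidene}-2-methyl-2-(p-tolylsulfonylmethyl)oxepan-3-yl]oxy}dimethylsilane | CC(C)(C)[Si](c1ccccc1)(c1ccccc1)OC/C=C1\CC[C@@H](O[Si](C)(C)C(C)(C)C)[C@](C)(CS(=O)(=O)c2ccc(C)cc2)OC1 | intermediate
18 | 4-methylpent-3-en-1-ol | CC(C)=CCCO | starting material
19 | 4-methylpent-3-enal | CC(C)=CCC=O | intermediate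
20 | (Z)-but-2-ene | C/C=C\C | starting material
21 | (Z)-but-2-enylpotassium | C/C=C\C[K] | intermediate
22 | (Z)-but-2-enyldiisopinocampheylborane (isopinocampheyl groups from (+)-α-pinene) | C/C=C\CB([C@@H]1C[C@@H]2C[C@H]([C@H]1C)C2(C)C)[C@@H]1C[C@@H]2C[C@H]([C@H]1C)C2(C)C | intermediate
23 | (3R,4R)-3,7-dimethylocta-1,6-dien-4-ol | C=C[C@@H](C)[C@H](O)CC=C(C)C | intermediate
24 | 1-({[(3R,4R)-3,7-dimethylocta-1,6-dien-4-yl]oxy}methyl)-4-methoxybenzene | C=C[C@@H](C)[C@H](OCc1ccc(OC)cc1)CC=C(C)C | intermediate
25 | 9-{(3R,4R)-4-[(4-methoxybenzyl)oxy]-3,7-dimethyloct-6-en-1-yl}-9-borabicyclo[3.3.1]nonane | B1(C2CCCC1CCC2)CC[C@@H](C)[C@H](OCc1ccc(OC)cc1)CC=C(C)C | intermediate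
26 | (3R,4R)-4-[(4-methoxybenzyl)oxy]-3,7-dimethyloct-6-en-1-ol | OCC[C@@H](C)[C@H](OCc1ccc(OC)cc1)CC=C(C)C | intermediate
27 | 1-({[(3R,4R)-1-iodo-3,7-dimethyloct-6-en-4-yl]oxy}methyl)-4-methoxybenzene | ICC[C@@H](C)[C@H](OCc1ccc(OC)cc1)CC=C(C)C | intermediate
28 | C1''-lithio derivative of 17 | CC(C)(C)[Si](c1ccccc1)(c1ccccc1)OC/C=C1\CC[C@@H](O[Si](C)(C)C(C)(C)C)[C@](C)(C([Li])S(=O)(=O)c2ccc(C)cc2)OC1 | intermediate
29 | tert-butyl{[(2R,3R)-6-{(E)-2-[(tert-butyldiphenylsilyl)oxy]ethylidene}-2-{(4R,5R)-5-[(4-methoxybenzyl)oxy]-4,8-dimethyl-1-(p-tolylsulfonyl)non-7-en-1-yl}-2-methyloxepan-3-yl]oxy}dimethylsilane (C1'' epimers) | CC(C)(C)[Si](c1ccccc1)(c1ccccc1)OC/C=C1\CC[C@@H](O[Si](C)(C)C(C)(C)C)[C@](C)(C(CC[C@@H](C)[C@H](OCc2ccc(OC)cc2)CC=C(C)C)S(=O)(=O)c2ccc(C)cc2)OC1 | intermediate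
30 | tert-butyl{[(2S,3R)-6-{(E)-2-[(tert-butyldiphenylsilyl)oxy]ethylidene}-2-{(4R,5R)-5-[(4-methoxybenzyl)oxy]-4,8-dimethylnon-7-en-1-yl}-2-methyloxepan-3-yl]oxy}dimethylsilane | CC(C)(C)[Si](c1ccccc1)(c1ccccc1)OC/C=C1\CC[C@@H](O[Si](C)(C)C(C)(C)C)[C@](C)(CCC[C@@H](C)[C@H](OCc2ccc(OC)cc2)CC=C(C)C)OC1 | intermediate
31 | (2S,3R)-6-[(E)-2-hydroxyethylidene]-2-{(4R,5R)-5-[(4-methoxybenzyl)oxy]-4,8-dimethylnon-7-en-1-yl}-2-methyloxepan-3-ol | OC/C=C1\CC[C@@H](O)[C@](C)(CCC[C@@H](C)[C@H](OCc2ccc(OC)cc2)CC=C(C)C)OC1 | intermediate
32 | (2S,3R)-3-acetoxy-6-[(E)-2-acetoxyethylidene]-2-{(4R,5R)-5-[(4-methoxybenzyl)oxy]-4,8-dimethylnon-7-en-1-yl}-2-methyloxepane | CC(=O)OC/C=C1\CC[C@@H](OC(C)=O)[C@](C)(CCC[C@@H](C)[C@H](OCc2ccc(OC)cc2)CC=C(C)C)OC1 | intermediate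
33 | (2S,3R)-3-acetoxy-6-[(E)-2-acetoxyethylidene]-2-[(4R,5R)-5-hydroxy-4,8-dimethylnon-7-en-1-yl]-2-methyloxepane (CNP0194639.1) | CC(=O)OC/C=C1\CC[C@@H](OC(C)=O)[C@](C)(CCC[C@@H](C)[C@H](O)CC=C(C)C)OC1 | target

## Step count and least certain steps

Total step count: 21. Longest linear sequence: 15 steps (steps 1–5, 7–11 and 17–21, from 1 to 33).

**Step 9 (key step).** The most likely failure is poor facial selectivity at C2, or induction in the opposite sense. Sulfur is the only controlling element, it sits outside the forming ring, and its influence on a seven-membered closure that creates a quaternary carbon has not been demonstrated. Slow closure would in addition allow simple reduction of the aldehyde or pinacol coupling. Two remarks come before the fallback. A poorly selective reaction still gives separable diastereomers. If the sense is opposite, the enantiomer of 10 is used with no other change.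

The fallback gives up induction and resolves instead; it sets out from 9 and 12 and rejoins the route at 16. Oxidation of 12 with mCPBA gives 1-methyl-4-(prop-1-yn-1-ylsulfonyl)benzene F1. Base-catalysed addition of 9 gives the (E)-vinyl sulfone acetal F2, and hydrolysis as in step 8 gives the vinyl sulfone aldehyde F3. SmI2/MeOH cyclisation (ketyl addition to a vinyl sulfone, relative control only) gives the racemic trans-hydroxy sulfone F4, already at the oxidation level of 16. Esterification with (S)-O-methylmandelic acid (DCC, DMAP) and chromatographic separation of the diastereomeric esters follow. Methanolysis (K2CO3, MeOH) of the (2R,3R)-configured mandelate F5 returns 16.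

**Step 7.** Kinetic anti-addition gives the Z enol ether, and equilibration to the E isomer may be incomplete. Base-induced isomerisation of the propynyl group to an allene, or attack of the alkoxide at sulfur, may also intervene, because a β-substituted alkynyl sulfoxide is a slower acceptor than an ethynyl one.

The fallback fixes the geometry in a small reagent first; it sets out from 12 (with 9) and rejoins at 13. Compound 12 is treated with NaOMe in MeOH to give (E)-2-methoxyprop-1-enyl (S)-p-tolyl sulfoxide F6, which is equilibrated in the alcohol and purified as the single E isomer. Alkoxide exchange with 9 (cat. KOt-Bu, toluene, methanol removed under reduced pressure) by addition–elimination at C2 then gives 13.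

**Step 17.** The carbanion 28 is neopentylic, so alkylation may be slow. It also carries O1 β to the carbanion, so warming may open the ring by β-elimination.

The fallback avoids a C1'' carbanion altogether; it sets out from 15 and 27 and rejoins at 32.
- Acetylation of 15 (Ac2O, pyridine, DMAP) gives the C3 acetate sulfoxide F7.
- Pummerer rearrangement (trifluoroacetic anhydride, 2,4,6-collidine, MeCN, 0 °C; then aqueous NaHCO3) gives the C1'' aldehyde F8, which has no α-hydrogen and cannot epimerise.
- Iodide 27 and PPh3 (MeCN, reflux) give the phosphonium iodide F9.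
- Wittig reaction of F8 with the ylide of F9 (NaN(SiMe3)2, THF, −78 °C) gives the (Z)-C1''=C2'' alkene F10.
- Diimide (2-nitrobenzenesulfonylhydrazide, Et3N), selective for the disubstituted alkene, gives the saturated acetate silyl ether F11.
- HF·pyridine removes the silyl group to give the C2' alcohol F12, and acetylation gives 32.

**Step 18.** Electron transfer creates carbanion character at C1'' β to O1, so reductive ring opening may compete with protonation.

The fallback turns the elimination into a deliberate one with a better leaving group; it sets out from 17 (through 28) and 26 and rejoins at 30. Dess–Martin oxidation of 26 gives (3R,4R)-4-[(4-methoxybenzyl)oxy]-3,7-dimethyloct-6-enal F13. Addition of 28 to F13 at −78 °C and trapping with Ac2O gives the β-acetoxy sulfone F14. Julia–Lythgoe reductive elimination (6% Na/Hg, Na2HPO4, MeOH–THF, −20 °C) expels acetate rather than O1 and gives the C1''=C2'' alkene F15. Diimide reduction of this disubstituted alkene gives 30.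

## Further compounds

F1 | step 9 | 1-methyl-4-(prop-1-yn-1-ylsulfonyl)benzene | CC#CS(=O)(=O)c1ccc(C)cc1
F2 | step 9 | tert-butyl{[(E)-6,6-diethoxy-3-({[(E)-1-(p-tolylsulfonyl)prop-1-en-2-yl]oxy}methyl)hex-2-en-1-yl]oxy}diphenylsilane | CCOC(CC/C(=C\CO[Si](c1ccccc1)(c1ccccc1)C(C)(C)C)CO/C(C)=C/S(=O)(=O)c1ccc(C)cc1)OCC
F3 | step 9 | (E)-6-[(tert-butyldiphenylsilyl)oxy]-4-({[(E)-1-(p-tolylsulfonyl)prop-1-en-2-yl]oxy}methyl)hex-4-enal | O=CCC/C(=C\CO[Si](c1ccccc1)(c1ccccc1)C(C)(C)C)CO/C(C)=C/S(=O)(=O)c1ccc(C)cc1
F4 | step 9 | racemic 16 (16 and its enantiomer) | CC(C)(C)[Si](c1ccccc1)(c1ccccc1)OC/C=C1\CC[C@@H](O)[C@](C)(CS(=O)(=O)c2ccc(C)cc2)OC1.CC(C)(C)[Si](c1ccccc1)(c1ccccc1)OC/C=C1\CC[C@H](O)[C@@](C)(CS(=O)(=O)c2ccc(C)cc2)OC1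
F5 | step 9 | (S)-2-methoxy-2-phenylacetate of 16 | CC(C)(C)[Si](c1ccccc1)(c1ccccc1)OC/C=C1\CC[C@@H](OC(=O)[C@@H](OC)c2ccccc2)[C@](C)(CS(=O)(=O)c2ccc(C)cc2)OC1
F6 | step 7 | 1-{(S)-[(E)-2-methoxyprop-1-en-1-yl]sulfinyl}-4-methylbenzene | CO/C(C)=C/[S@](=O)c1ccc(C)cc1
F7 | step 17 | (2R,3R)-6-{(E)-2-[(tert-butyldiphenylsilyl)oxy]ethylidene}-2-methyl-2-{[(S)-p-tolylsulfinyl]methyl}oxepan-3-yl acetate | CC(C)(C)[Si](c1ccccc1)(c1ccccc1)OC/C=C1\CC[C@@H](OC(C)=O)[C@](C)(C[S@](=O)c2ccc(C)cc2)OC1
F8 | step 17 | 6-{(E)-2-[(tert-butyldiphenylsilyl)oxy]ethylidene}-2-formyl-2-methyloxepan-3-yl acetate (ring configuration as in 33) | CC(C)(C)[Si](c1ccccc1)(c1ccccc1)OC/C=C1\CC[C@@H](OC(C)=O)[C@](C)(C=O)OC1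
F9 | step 17 | {(3R,4R)-4-[(4-methoxybenzyl)oxy]-3,7-dimethyloct-6-en-1-yl}triphenylphosphonium iodide | [I-].c1ccccc1[P+](c1ccccc1)(c1ccccc1)CC[C@@H](C)[C@H](OCc1ccc(OC)cc1)CC=C(C)C
F10 | step 17 | C3 acetate, C2' silyl ether, C5'' p-methoxybenzyl ether with (Z)-C1''=C2'' alkene | CC(C)(C)[Si](c1ccccc1)(c1ccccc1)OC/C=C1\CC[C@@H](OC(C)=O)[C@](C)(/C=C\C[C@@H](C)[C@H](OCc2ccc(OC)cc2)CC=C(C)C)OC1
F11 | step 17 | (2S,3R)-6-{(E)-2-[(tert-butyldiphenylsilyl)oxy]ethylidene}-2-{(4R,5R)-5-[(4-methoxybenzyl)oxy]-4,8-dimethylnon-7-en-1-yl}-2-methyloxepan-3-yl acetate | CC(C)(C)[Si](c1ccccc1)(c1ccccc1)OC/C=C1\CC[C@@H](OC(C)=O)[C@](C)(CCC[C@@H](C)[C@H](OCc2ccc(OC)cc2)CC=C(C)C)OC1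
F12 | step 17 | (2S,3R)-6-[(E)-2-hydroxyethylidene]-2-{(4R,5R)-5-[(4-methoxybenzyl)oxy]-4,8-dimethylnon-7-en-1-yl}-2-methyloxepan-3-yl acetate | OC/C=C1\CC[C@@H](OC(C)=O)[C@](C)(CCC[C@@H](C)[C@H](OCc2ccc(OC)cc2)CC=C(C)C)OC1
F13 | step 18 | (3R,4R)-4-[(4-methoxybenzyl)oxy]-3,7-dimethyloct-6-enal | O=CC[C@@H](C)[C@H](OCc1ccc(OC)cc1)CC=C(C)C
F14 | step 18 | C2''-acetoxy C1''-sulfone adduct of 28 and F13 (mixture at C1'' and C2'') | CC(C)(C)[Si](c1ccccc1)(c1ccccc1)OC/C=C1\CC[C@@H](O[Si](C)(C)C(C)(C)C)[C@](C)(C(C(OC(C)=O)C[C@@H](C)[C@H](OCc2ccc(OC)cc2)CC=C(C)C)S(=O)(=O)c2ccc(C)cc2)OC1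
F15 | step 18 | (E)-C1''=C2'' alkene analogue of 30 | CC(C)(C)[Si](c1ccccc1)(c1ccccc1)OC/C=C1\CC[C@@H](O[Si](C)(C)C(C)(C)C)[C@](C)(/C=C/C[C@@H](C)[C@H](OCc2ccc(OC)cc2)CC=C(C)C)OC1
A1 | alternative 1 | 7-allyl-6-(tert-butyldimethylsilyloxy)-7-methyloxepan-2-one | O=C1CCC[C@@H](O[Si](C)(C)C(C)(C)C)[C@](C)(CC=C)O1
A2 | alternative 1 | 2-allyl-3-(tert-butyldimethylsilyloxy)-2-methylcyclohexan-1-one | O=C1CCC[C@@H](O[Si](C)(C)C(C)(C)C)[C@]1(C)CC=C
A3 | alternative 1 | 2-allyl-2-methylcyclohexane-1,3-dione | O=C1CCCC(=O)C1(C)CC=C
A4 | alternative 2 | 6-vinyl-2,3,4,7-tetrahydrooxepine with C3 acetate and C5'' silyl ether | C=CC1=CC[C@@H](OC(C)=O)[C@](C)(CCC[C@@H](C)[C@H](O[Si](C)(C)C(C)(C)C)CC=C(C)C)OC1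
A5 | alternative 2 | open-chain enyne: C2 propargyl ether, C3 acetate bearing an allyl group, C5'' silyl ether | C#CCO[C@@](C)(CCC[C@@H](C)[C@H](O[Si](C)(C)C(C)(C)C)CC=C(C)C)[C@@H](CC=C)OC(C)=O
A6 | alternative 3 | 6-alkylidene oxepan-3-one with the full side chain | CC(C)(C)[Si](c1ccccc1)(c1ccccc1)OC/C=C1\CCC(=O)[C@](C)(CCC[C@@H](C)[C@H](OCc2ccc(OC)cc2)CC=C(C)C)OC1
A7 | alternative 3 | 1-hydroxycyclopropyl tertiary ether of the (Z)-2-iodoallyl unit | CC(C)(C)[Si](c1ccccc1)(c1ccccc1)OC/C=C(\I)CO[C@@](C)(CCC[C@@H](C)[C@H](OCc2ccc(OC)cc2)CC=C(C)C)C1(O)CC1
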